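The constants come first, and the earlier flasks give them. Substrate's fall reads 0.118 min⁻¹ in elm, and at 10.0 min it stands at 30.3% in oak against 30.4% in elm, although oak got 0.36 equiv of first nucleophile and elm 1.1 equiv. Substrate's loss therefore doesn't follow that charge.

| run | time / min | target / % | substrate / % |
|---|---|---|---|
| oak | 0.833 | 3.8 | 90.3 |
| oak | 2.00 | 13.0 | 78.4 |
| oak | 5.00 | 26.6 | 55.1 |
| oak | 10.0 | 30.6 | 30.3 |
| elm | 1.33 | 11.8 | 84.9 |
| elm | 4.00 | 33.3 | 61.8 |
| elm | 6.00 | 43.9 | 48.5 |
| elm | 10.0 | 55.5 | 30.4 |

(each reading ± 0.3 percentage points)

Target needs both turned-over substrate and first nucleophile. Taking one of each per target, its supply is the smaller of the two, and in oak that is the charge (the limiting reagent), 0.36 equiv against 69.7% turned over. Target over that smaller supply, the supply yield, reads 85.0% in oak. In elm the smaller supply is the turned-over substrate, and the reading is 79.7%.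

in all of them: substrate 0.30 M; gas 42 mM (held)
- oak: first nucleophile 0.36 equiv; run made earlier
- elm: first nucleophile 1.1 equiv; run made earlier
- Monday's: first nucleophile 0.250 equiv; time 15 min
- Saturday's: first nucleophile 0.500 equiv; time 15 min
- Sunday's: first nucleophile 1.00 equiv; time 15 min

- amount of target at the end, in percent of the substrate charged for Monday's, Saturday's, Sunday's, in this order
- the course of these numbers from the first flask to the last (hardly changes / falls, then rises / falls all the way / rises, then falls / rises all the way)

- the earlier runs were read with a standard deviation of 0.3 percentage points
- at the start none of the gas is in solution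
- "hardly changes" means that all values lie within two and a half points (for a concentration: within two and a half percent of the largest)

The decision for the next run is whether Sunday's 1.00 equiv earns its charge over Saturday's 0.500 equiv. At that rate about 83.1% of the substrate should have turned over by 15 min, which exceeds Saturday's charge and Monday's, so this reckoning takes Monday's and Saturday's as limited by their charges. Oak's yield gives them 21.2% and 42.5%. Sunday's supply is the turned-over substrate, and elm's yield gives 66.2%. Doubling Saturday's charge thus buys 1.56 times the target, and the full charge stays in the plan.

The forecast stands lower, at 16.5%, 34.5% and 59%, with the course rises all the way, on the ground that “target slowly decays”. This reckoning shares that course but not those values.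

The flasks give 19.9%, 40.4% and 62.3%, and the course rises all the way.

    substrate → intermediate (k = 0.120 min⁻¹)
    second nucleophile + intermediate → other capture product (k = 10.0 M⁻¹ min⁻¹)
    gas ⇌ second nucleophile, rate k3*(csat - [second nucleophile]) (kL = 0.190 min⁻¹)
    second nucleophile ⇌ dormant form (K = 70.0, k = 0.0390 min⁻¹)
    first nucleophile + intermediate → target (k = 14.0 M⁻¹ min⁻¹)
    target ⇌ isomer of the product (K = 0.370, k = 0.0310 min⁻¹)

The supply yield comes to 79.6% on Monday's flask and 80.8% on Saturday's, against the 85.0% read in oak. Monday's first nucleophile fell under a fiftieth of its charge at 7.03 min, earlier than the 15 min end, and stood at 1.27% of its own charge at 7.50 min; from that reading to the end target went from 21.9% to 19.9% while isomer of the product reached 5.07%, the two together making 25.0%, level with the charge.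

(The data were generated by integration from invented constants, and the scatter is random.)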